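I started from a ratio: how fast E fell late in a run over how fast it fell early. I took E's logarithm to fall at a pace proportional to free J (pseudo-first-order in E), so that ratio reads free J late as a fraction of the charge.

| setting | east | north | gamma | alpha |
|---|---|---|---|---|
| E | 23 mM | 23 mM | 23 mM | 23 mM |
| J | 32 mM | 76 mM | 28.0 mM | 55.0 mM |
| G | 1.15 mM | 1.15 mM | 1.15 mM | 1.15 mM |
| remark | run made earlier | run made earlier |  |  |
| time |  |  | 40 h | 40 h |

| run | time / h | E / % | X / % |
|---|---|---|---|
| east | 3.00 | 77 | 20 |
| east | 6.00 | 65 | 32 |
| east | 10.0 | 51 | 39 |
| east | 12.0 | 51 | 45 |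
| east | 15.0 | 46 | 48 |
| east | 20.0 | 43 | 55 |
| north | 3.00 | 59 | 43 |
| north | 6.00 | 31 | 58 |
| north | 10.0 | 22 | 75 |
| north | 12.0 | 17 | 77 |
| north | 15.0 | 11 | 81 |
| north | 20.0 | 8 | 84 |

(scatter of a reading: 2 percentage points)

* part of the E that has reacted at the end, gamma
* part of the E that has reacted at the end, alpha
* what raising the concentration of J from its lowest to its highest value here does to the part of the E that has reacted (changes below 5 percentage points count as none) (it rises / no change / it falls)



In the east run, X gained per hour over mean E in the first interval gave an early pace of 0.0753 h⁻¹. The logarithm of E from 10.0 h to 20.0 h gave a late pace of 0.0171 h⁻¹. So about 7.25 mM of J was free near 15.0 h, when X read 48%, and each X had cost 2.24 J.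

The north run, reckoned the same way, gave 0.180 h⁻¹ early, 0.101 h⁻¹ late, about 42.6 mM of J free, and a cost of 1.79. The two ways part, and each late pace rests on a few readings with a scatter of 2 percentage points, so I could blame no single reading and took the mean, 2.02, as a rough figure. I called this the J bill, the J gone for each X made.

The charge over the bill sets a ceiling on X. For gamma it was 60.4% of the E charged, and with about 5.00% of E missing from the balance, I expected reaction to stop near 65.4%, a ceiling rather than a figure for the asked time. For alpha the ceiling was 119%, past the whole of E.

The forecast read “a reversible E + J ⇌ X” and gave 65% (57% to 72%) for gamma, 85% (78% to 91%) for alpha, and said of more J: it rises.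

The flask gave 61.7% for gamma and 92.8% for alpha: it rises, by 31 points.

    J + D ⇌ L, settled at all times (K = 23000 M⁻¹)
    E + J ⇌ D + X (K = 2.20, k = 7.70 × 10⁻⁴ M⁻¹ s⁻¹)
    E + G → Q (k = 0.0140 M⁻¹ s⁻¹)

The second J goes into L, since each X comes with a D that binds one. The end states of gamma and alpha give bills of 1.98 and 2.00. Alpha reached 92.8% of its E reacted, against 61.7% with gamma's J charge, because of its larger J charge. After 400 h, gamma's X was 61.2%, with J at 2.46% of its charge, against the ceiling of 60.4% reckoned above.

A further flask like alpha but charged with 92 mM of E has a ceiling near 29.7% of X by the same bill. The simulation gave 30.9% X there after 40.0 h, with 67.9% of E left.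

The numbers in the tables come from a simulation with made-up constants; noise was put on by code.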